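**Plan** (ring atoms O1, C2–C5; side chain C1'–C16')
1. Cuts: C5–C1' as a vinylogous aldol bond, after raising the C3' CH2OH to CHO; then the lactone O1–C2 bond, back to a (Z)-γ-hydroxy enoate; then the chain at C3'–C4', back to (2E,6E)-farnesyl bromide.
2. Enabling feature: the oxygen on C5 and the oxidised carbon on C3' stand 1,5 across the C2'=C3' alkene (δ-hydroxy-α-alkyl-enal pattern). C5 and C2 are cis on the ring C3=C4 bond, so the electrophile is the open (Z)-formyl acrylate form of a γ-hydroxybutenolide.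
3. Forward, chain piece: farnesyl bromide → Weinreb amide → vinyl ketone → 2-alkylbut-2-enal → silyl dienol ether 7. Ring piece: furan-3-ylmethanol → silyl ether → singlet-oxygen hydroxybutenolide → (Z)-aldehyde ester 12.
4. Union of 12 and 7 forms C5–C1' and the C2'=C3' alkene; the butenolide ring then closes by lactonisation; Luche reduction and desilylation finish.
5. Stereochemistry: C5 (R) from a tryptophan-derived oxazaborolidinone (re-face attack on the formyl group); 2'E from the open transition state and the enal preference; 6'E,10'E carried from the farnesyl bromide.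

Key step: step 8

Assumption: the facial sense of the oxazaborolidinone in step 8 is assigned by analogy with its behaviour toward simple aldehydes; if it proves opposite here, the promoter from (R)-tryptophan is used instead.

**Step 1**
Reactants: 1 (2E,6E)-farnesyl bromide; 2 N-methoxy-N-methylacetamide
Product: 3 (4E,8E)-N-methoxy-N,5,9,13-tetramethyltetradeca-4,8,12-trienamide
Conditions: LiN(iPr)2, THF, −78 °C; then 1, −78 → −40 °C
Reagents that add atoms: none
Why: SN2 alkylation of the lithium amide enolate by the primary allylic bromide should give the chain-extended Weinreb amide with both alkene geometries untouched (enolate alkylation).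

**Step 2**
Reactants: 3 Weinreb amide
Product: 4 (6E,10E)-7,11,15-trimethylhexadeca-1,6,10,14-tetraen-3-one
Conditions: CH2=CHMgBr, THF, 0 °C; inverse quench into cold 1 M HCl
Reagents that add atoms: vinylmagnesium bromide (C=C[Mg]Br)
Why: The chelated tetrahedral intermediate of the Weinreb ketone synthesis stops at mono-addition, and the acidic inverse quench keeps the liberated amine from adding to the enone.

**Step 3**
Reactants: 4 vinyl ketone
Product: 6 (2E,5E,9E)-2-ethylidene-6,10,14-trimethylpentadeca-5,9,13-trienal, via methoxydiene 5 (not isolated)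
Conditions: Ph3P(CH2OMe)Cl, KOtBu, THF, 0 °C; 4, −78 → 0 °C; then 10% aq. oxalic acid, THF, rt
Reagents that add atoms: (methoxymethyl)triphenylphosphonium chloride (COC[P+](c1ccccc1)(c1ccccc1)c1ccccc1.[Cl-]); water (O)
Why: Wittig methoxymethylenation at the ketone carbonyl followed by mild hydrolysis of the dienol ether should give the one-carbon-homologated aldehyde, which settles as the conjugated (E)-enal with CHO trans to the methyl group (any β,γ-isomer converges in step 4).

**Step 4**
Reactants: 6 enal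
Product: 7 tert-butyl{[(1E,5E,9E)-2-ethenyl-6,10,14-trimethylpentadeca-1,5,9,13-tetraen-1-yl]oxy}dimethylsilane
Conditions: TBSOTf, Et3N, CH2Cl2, 0 °C
Reagents that add atoms: tert-butyldimethylsilyl trifluoromethanesulfonate (CC(C)(C)[Si](C)(C)OS(=O)(=O)C(F)(F)F)
Why: O-Silylation of the enal and γ-deprotonation by the amine (soft enolisation) should give the 1-silyloxy-1,3-diene; it is drawn 1E, and either enol-ether geometry serves in step 8.

**Step 5**
Reactants: 8 furan-3-ylmethanol
Product: 9 tert-butyl(furan-3-ylmethoxy)dimethylsilane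
Conditions: TBSCl, imidazole, CH2Cl2, rt
Reagents that add atoms: tert-butyldimethylsilyl chloride (CC(C)(C)[Si](C)(C)Cl)
Why: Standard silylation of a primary alcohol protects the future C4 hydroxymethyl group through the oxidation and the aldol step.

**Step 6**
Reactants: 9 silyl furan
Product: 11 4-({[tert-butyl(dimethyl)silyl]oxy}methyl)-5-hydroxyfuran-2(5H)-one, via furan endoperoxide 10 (not isolated)
Conditions: O2, hν (visible), 5,10,15,20-tetraphenylporphyrin (cat.), iPr2NEt, CH2Cl2, −78 °C
Reagents that add atoms: dioxygen (O=O)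
Why: [4+2] addition of singlet oxygen to the furan and removal by the hindered base of the endoperoxide bridgehead hydrogen remote from the substituent should place the carbonyl away from, and the lactol next to, the substituted carbon (base-directed regioselective furan photooxygenation).

**Step 7**
Reactants: 11 hydroxybutenolide
Product: 12 methyl (2Z)-4-{[tert-butyl(dimethyl)silyl]oxy}-3-formylbut-2-enoate
Conditions: MeI, K2CO3, DMF, 0 °C; used directly
Reagents that add atoms: iodomethane (CI)
Why: The lactol is in equilibrium with its ring-opened (Z)-formyl carboxylate under carbonate, and SN2 esterification of the carboxylate should trap the open form with the cis geometry inherited from the ring.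

**Step 8**
Reactants: 12 (Z)-aldehyde ester; 7 silyl dienol ether
Product: 14 (2E,5E,9E)-2-{2-[(2R)-3-({[tert-butyl(dimethyl)silyl]oxy}methyl)-5-oxo-2,5-dihydrofuran-2-yl]ethylidene}-6,10,14-trimethylpentadeca-5,9,13-trienal, via open hydroxy ester 13 (not isolated)
Conditions: (4S)-4-(1H-indol-3-ylmethyl)-3-(4-methylbenzenesulfonyl)-2-phenyl-1,3,2-oxazaborolidin-5-one (0.5 equiv), iPrOH, EtCN, −78 °C; then pyridinium p-toluenesulfonate (cat.), CH2Cl2, rt
Reagents that add atoms: none
Why: The boron Lewis acid binds the formyl oxygen of 12 and the terminal (γ) CH2 of dienol ether 7 attacks the formyl carbon through an open, antiperiplanar transition state; the silyl group is passed to iPrOH and the enal is released, which forms the C5–C1' bond and the C2'=C3' alkene together. The closest known reaction type is the oxazaborolidinone-promoted vinylogous Mukaiyama aldol addition of aldehyde-derived α-alkyl silyl dienol ethers to aldehydes. The butenolide ring then closes by 5-exo-trig lactonisation of the new C5 hydroxyl onto the cis methyl ester, which the (Z) geometry of 12 makes possible. The only new stereocentre, C5, is controlled by the promoter: the indole of the (S)-tryptophan unit is expected to shield one formyl face so that attack comes on the re face, which gives (R). The step needs γ- over α-attack (the α-carbon is fully substituted and the boron-bound aldehyde is bulky), 1,2- over 1,4-addition (activation is at the formyl oxygen, at −78 °C), and E geometry at C2'=C3' (s-trans diene in the open transition state, and the α-alkyl enal strongly prefers CHO trans to the β-substituent).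

**Step 9**
Reactants: 14 butenolide enal
Product: 15 (5R)-4-({[tert-butyl(dimethyl)silyl]oxy}methyl)-5-[(2E,6E,10E)-3-(hydroxymethyl)-7,11,15-trimethylhexadeca-2,6,10,14-tetraen-1-yl]furan-2(5H)-one
Conditions: NaBH4, CeCl3·7H2O, MeOH, −78 °C
Reagents that add atoms: none
Why: Luche conditions should reduce the aldehyde 1,2 to the allylic alcohol and leave the less electrophilic butenolide and C5 untouched.

**Step 10**
Reactants: 15 silyl ether
Product: 16 hippolide E, (5R)-4-(hydroxymethyl)-5-[(2E,6E,10E)-3-(hydroxymethyl)-7,11,15-trimethylhexadeca-2,6,10,14-tetraen-1-yl]furan-2(5H)-one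
Conditions: HF·pyridine, pyridine, THF, 0 °C → rt
Reagents that add atoms: none
Why: Buffered fluoride desilylation of the primary silyl ether is mild enough to spare the base-sensitive γ-hydrogen at C5 and the allylic alcohols.

**Compound list**
1 | (2E,6E)-farnesyl bromide, (2E,6E)-1-bromo-3,7,11-trimethyldodeca-2,6,10-triene | CC(C)=CCC/C(C)=C/CC/C(C)=C/CBr | starting material
2 | N-methoxy-N-methylacetamide | CC(=O)N(C)OC | starting material
3 | (4E,8E)-N-methoxy-N,5,9,13-tetramethyltetradeca-4,8,12-trienamide | CC(C)=CCC/C(C)=C/CC/C(C)=C/CCC(=O)N(C)OC | intermediate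
4 | (6E,10E)-7,11,15-trimethylhexadeca-1,6,10,14-tetraen-3-one | CC(C)=CCC/C(C)=C/CC/C(C)=C/CCC(=O)C=C | intermediate
5 | (6E,10E)-3-(methoxymethylidene)-7,11,15-trimethylhexadeca-1,6,10,14-tetraene (enol ether geometry mixed) | CC(C)=CCC/C(C)=C/CC/C(C)=C/CCC(=COC)C=C | intermediate
6 | (2E,5E,9E)-2-ethylidene-6,10,14-trimethylpentadeca-5,9,13-trienal | CC(C)=CCC/C(C)=C/CC/C(C)=C/CC/C(C=O)=C\C | intermediate
7 | tert-butyl{[(1E,5E,9E)-2-ethenyl-6,10,14-trimethylpentadeca-1,5,9,13-tetraen-1-yl]oxy}dimethylsilane | CC(C)=CCC/C(C)=C/CC/C(C)=C/CC/C(C=C)=C\O[Si](C)(C)C(C)(C)C | intermediate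
8 | furan-3-ylmethanol | OCc1ccoc1 | starting material
9 | tert-butyl(furan-3-ylmethoxy)dimethylsilane | CC(C)(C)[Si](C)(C)OCc1ccoc1 | intermediate
10 | 5-({[tert-butyl(dimethyl)silyl]oxy}methyl)-2,3,7-trioxabicyclo[2.2.1]hept-5-ene | CC(C)(C)[Si](C)(C)OCC1=CC2OOC1O2 | intermediate
11 | 4-({[tert-butyl(dimethyl)silyl]oxy}methyl)-5-hydroxyfuran-2(5H)-one (racemic lactol) | CC(C)(C)[Si](C)(C)OCC1=CC(=O)OC1O | intermediate
12 | methyl (2Z)-4-{[tert-butyl(dimethyl)silyl]oxy}-3-formylbut-2-enoate | COC(=O)/C=C(\C=O)CO[Si](C)(C)C(C)(C)C | intermediate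
13 | methyl (2Z,4R,6E,10E,14E)-3-({[tert-butyl(dimethyl)silyl]oxy}methyl)-7-formyl-4-hydroxy-11,15,19-trimethylicosa-2,6,10,14,18-pentaenoate | CC(C)=CCC/C(C)=C/CC/C(C)=C/CC/C(=C\C[C@@H](O)/C(CO[Si](C)(C)C(C)(C)C)=C\C(=O)OC)C=O | intermediate
14 | (2E,5E,9E)-2-{2-[(2R)-3-({[tert-butyl(dimethyl)silyl]oxy}methyl)-5-oxo-2,5-dihydrofuran-2-yl]ethylidene}-6,10,14-trimethylpentadeca-5,9,13-trienal | CC(C)=CCC/C(C)=C/CC/C(C)=C/CC/C(=C\C[C@H]1OC(=O)C=C1CO[Si](C)(C)C(C)(C)C)C=O | intermediate
15 | (5R)-4-({[tert-butyl(dimethyl)silyl]oxy}methyl)-5-[(2E,6E,10E)-3-(hydroxymethyl)-7,11,15-trimethylhexadeca-2,6,10,14-tetraen-1-yl]furan-2(5H)-one | CC(C)=CCC/C(C)=C/CC/C(C)=C/CC/C(=C\C[C@H]1OC(=O)C=C1CO[Si](C)(C)C(C)(C)C)CO | intermediate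
16 | hippolide E, (5R)-4-(hydroxymethyl)-5-[(2E,6E,10E)-3-(hydroxymethyl)-7,11,15-trimethylhexadeca-2,6,10,14-tetraen-1-yl]furan-2(5H)-one | CC(C)=CCC/C(C)=C/CC/C(C)=C/CC/C(=C\C[C@H]1OC(=O)C=C1CO)CO | target

**Step count and risks**
Total steps: 10. Longest linear sequence: 7 steps (steps 1–4, then 8–10).

Step 8. What may go wrong: insufficient facial discrimination at the formyl group by the boron promoter, and conjugate addition to the doubly activated C2=C3 bond in competition with 1,2-addition. The fallback is an auxiliary-controlled vinylogous aldol that sets out from 6 (and uses 12) and comes back at 15. Pinnick oxidation of 6 (NaClO2, NaH2PO4, 2-methylbut-2-ene, tBuOH/H2O) should give (2E,5E,9E)-2-ethylidene-6,10,14-trimethylpentadeca-5,9,13-trienoic acid F1. Acylation through the pivaloyl mixed anhydride (pivaloyl chloride, Et3N, then 4-(propan-2-yl)-1,3-oxazolidin-2-one of the enantiomeric series that leads to the (R)-alcohol, LiCl) gives 3-[(2E,5E,9E)-2-ethylidene-6,10,14-trimethylpentadeca-5,9,13-trienoyl]-4-(propan-2-yl)-1,3-oxazolidin-2-one F2. γ-Deprotonation and O-silylation (NaN(SiMe3)2, TBSCl, THF, −78 °C) give the vinylketene silyl N,O-acetal 3-[(5E,9E)-1-{[tert-butyl(dimethyl)silyl]oxy}-2-ethenyl-6,10,14-trimethylpentadeca-1,5,9,13-tetraen-1-yl]-4-(propan-2-yl)-1,3-oxazolidin-2-one F3. Its TiCl4-mediated addition to 12 (CH2Cl2, −78 °C), where the auxiliary directs the remote addition, gives methyl (2Z,4R,6E,10E,14E)-3-({[tert-butyl(dimethyl)silyl]oxy}methyl)-4-hydroxy-11,15,19-trimethyl-7-{[2-oxo-4-(propan-2-yl)-1,3-oxazolidin-3-yl]carbonyl}icosa-2,6,10,14,18-pentaenoate F4. This lactonises with pyridinium p-toluenesulfonate to 3-[(2E,5E,9E)-2-{2-[(2R)-3-({[tert-butyl(dimethyl)silyl]oxy}methyl)-5-oxo-2,5-dihydrofuran-2-yl]ethylidene}-6,10,14-trimethylpentadeca-5,9,13-trienoyl]-4-(propan-2-yl)-1,3-oxazolidin-2-one F5. Reductive removal of the auxiliary (NaBH4, THF/H2O, 0 °C) then gives 15 directly. The auxiliary is the valinol-derived one, taken as whichever enantiomer the transition-state model calls for.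

Step 7. What may go wrong: alkylation at the lactol oxygen instead of the carboxylate, and Z to E isomerisation of the liberated formyl acrylate during isolation. The fallback carries the acyl group as a Weinreb amide, sets out from 11 and comes back at 14. NaBH4 reduction of lactol 11 (MeOH, 0 °C, acidic work-up) should give 4-({[tert-butyl(dimethyl)silyl]oxy}methyl)furan-2(5H)-one F6. Aminolysis (MeNHOMe·HCl, AlMe3, CH2Cl2) opens it to (2E)-3-({[tert-butyl(dimethyl)silyl]oxy}methyl)-4-hydroxy-N-methoxy-N-methylbut-2-enamide F7, with the amide cis to the free CH2OH. MnO2 oxidation gives (2Z)-4-{[tert-butyl(dimethyl)silyl]oxy}-3-formyl-N-methoxy-N-methylbut-2-enamide F8, which has no ambident carboxylate. Under the conditions of step 8, F8 and 7 should give (2Z,4R,6E,10E,14E)-3-({[tert-butyl(dimethyl)silyl]oxy}methyl)-7-formyl-4-hydroxy-N-methoxy-N,11,15,19-tetramethylicosa-2,6,10,14,18-pentaenamide F9. Acid-catalysed lactonisation (camphorsulfonic acid, CH2Cl2) then gives 14.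

Step 3. What may go wrong: conjugate addition of the ylide to the vinyl ketone, or base-induced polymerisation of the vinyl ketone, in competition with carbonyl olefination. The fallback avoids the vinyl ketone, sets out from 3 and comes back at 6. Chloromethyllithium (ICH2Cl, MeLi·LiBr, THF, −78 °C) should convert 3 into (5E,9E)-1-chloro-6,10,14-trimethylpentadeca-5,9,13-trien-2-one F10. CH2=CHMgBr adds to give (6E,10E)-3-(chloromethyl)-7,11,15-trimethylhexadeca-1,6,10,14-tetraen-3-ol F11. NaOH closes it to 2-ethenyl-2-[(3E,7E)-4,8,12-trimethyltrideca-3,7,11-trien-1-yl]oxirane F12. Meinwald rearrangement (BF3·OEt2 cat., CH2Cl2, −78 °C; 1,2-hydride shift) followed by Et3N to bring the alkene into conjugation gives 6.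

**Further compounds**
F1 | step 8 | (2E,5E,9E)-2-ethylidene-6,10,14-trimethylpentadeca-5,9,13-trienoic acid | CC(C)=CCC/C(C)=C/CC/C(C)=C/CC/C(C(=O)O)=C\C
F2 | step 8 | 3-[(2E,5E,9E)-2-ethylidene-6,10,14-trimethylpentadeca-5,9,13-trienoyl]-4-(propan-2-yl)-1,3-oxazolidin-2-one (hand of the auxiliary not drawn in F2–F5) | CC(C)=CCC/C(C)=C/CC/C(C)=C/CC/C(C(=O)N1C(C(C)C)COC1=O)=C\C
F3 | step 8 | 3-[(5E,9E)-1-{[tert-butyl(dimethyl)silyl]oxy}-2-ethenyl-6,10,14-trimethylpentadeca-1,5,9,13-tetraen-1-yl]-4-(propan-2-yl)-1,3-oxazolidin-2-one (ketene acetal geometry not specified) | CC(C)=CCC/C(C)=C/CC/C(C)=C/CCC(C=C)=C(O[Si](C)(C)C(C)(C)C)N1C(C(C)C)COC1=O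
F4 | step 8 | methyl (2Z,4R,6E,10E,14E)-3-({[tert-butyl(dimethyl)silyl]oxy}methyl)-4-hydroxy-11,15,19-trimethyl-7-{[2-oxo-4-(propan-2-yl)-1,3-oxazolidin-3-yl]carbonyl}icosa-2,6,10,14,18-pentaenoate | CC(C)=CCC/C(C)=C/CC/C(C)=C/CC/C(=C\C[C@@H](O)/C(CO[Si](C)(C)C(C)(C)C)=C\C(=O)OC)C(=O)N1C(C(C)C)COC1=O
F5 | step 8 | 3-[(2E,5E,9E)-2-{2-[(2R)-3-({[tert-butyl(dimethyl)silyl]oxy}methyl)-5-oxo-2,5-dihydrofuran-2-yl]ethylidene}-6,10,14-trimethylpentadeca-5,9,13-trienoyl]-4-(propan-2-yl)-1,3-oxazolidin-2-one | CC(C)=CCC/C(C)=C/CC/C(C)=C/CC/C(=C\C[C@H]1OC(=O)C=C1CO[Si](C)(C)C(C)(C)C)C(=O)N1C(C(C)C)COC1=O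
F6 | step 7 | 4-({[tert-butyl(dimethyl)silyl]oxy}methyl)furan-2(5H)-one | CC(C)(C)[Si](C)(C)OCC1=CC(=O)OC1
F7 | step 7 | (2E)-3-({[tert-butyl(dimethyl)silyl]oxy}methyl)-4-hydroxy-N-methoxy-N-methylbut-2-enamide | CON(C)C(=O)/C=C(\CO)CO[Si](C)(C)C(C)(C)C
F8 | step 7 | (2Z)-4-{[tert-butyl(dimethyl)silyl]oxy}-3-formyl-N-methoxy-N-methylbut-2-enamide | CON(C)C(=O)/C=C(\C=O)CO[Si](C)(C)C(C)(C)C
F9 | step 7 | (2Z,4R,6E,10E,14E)-3-({[tert-butyl(dimethyl)silyl]oxy}methyl)-7-formyl-4-hydroxy-N-methoxy-N,11,15,19-tetramethylicosa-2,6,10,14,18-pentaenamide | CC(C)=CCC/C(C)=C/CC/C(C)=C/CC/C(=C\C[C@@H](O)/C(CO[Si](C)(C)C(C)(C)C)=C\C(=O)N(C)OC)C=O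
F10 | step 3 | (5E,9E)-1-chloro-6,10,14-trimethylpentadeca-5,9,13-trien-2-one | CC(C)=CCC/C(C)=C/CC/C(C)=C/CCC(=O)CCl
F11 | step 3 | (6E,10E)-3-(chloromethyl)-7,11,15-trimethylhexadeca-1,6,10,14-tetraen-3-ol (racemic) | CC(C)=CCC/C(C)=C/CC/C(C)=C/CCC(O)(CCl)C=C
F12 | step 3 | 2-ethenyl-2-[(3E,7E)-4,8,12-trimethyltrideca-3,7,11-trien-1-yl]oxirane (racemic) | CC(C)=CCC/C(C)=C/CC/C(C)=C/CCC1(C=C)CO1
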